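## Retrosynthetic overview

1. Flemistrictin D is traced back, through removal of two acetyl groups and DDQ dehydrogenation of C3–C4, to the saturated 6-acyl chromane-5,8-diol. Its C6–acyl bond is cut to 3-phenylpropanoic acid and 7-methoxy-2,2-dimethylchromane-5,8-diol (Friedel–Crafts acylation).
2. Feature on which the strategy rests: the benzene ring C4a–C5–C6–C7–C8–C8a carries para hydroxyls at C5 and C8 and the methoxy group at C7 beside C8. It shares the C4a–C8a edge with the pyran ring, with O1 on C8a, so it is a methoxyhydroquinone fused to a cyclic enol ether.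
3. Key disconnection: the C5–C4a bond, and with it the whole benzene ring, is undone to a 4-hydroxy-3-methoxycyclobutenone that carries the dihydropyranyl group on C4 (thermal 4π opening, then 6π closure).
4. This cyclobutenone comes from 3-methoxycyclobutene-1,2-dione (dimethyl squarate, reduction, loss of methanol) and 6-lithio-2,2-dimethyl-3,4-dihydro-2H-pyran (hetero-Diels–Alder adduct of acrolein and 2-methylpropene).
5. Ring order: pyran ring first (step 1), benzene ring second (step 5); the C3=C4 double bond of the pyran ring is introduced last.

Key step: step 5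

Remark: the target has no stereocenter; the stereocenters that appear on the way are racemic and transient.

## Route

Step 1
Reactants: 1 acrolein, 2 2-methylpropene
Product: 3 2,2-dimethyl-3,4-dihydro-2H-pyran
Conditions: neat (2 in excess), BHT (cat.), steel autoclave, 190 °C
Reagents that add atoms: none
Why: Thermal hetero-Diels–Alder reaction with inverse electron demand, in which acrolein is the 1-oxadiene and the more substituted alkene carbon, which best carries positive charge in the asynchronous transition state, bonds to oxygen, so the 2,2-dimethyl regioisomer should form.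

Step 2
Reactants: 4 dimethyl squarate
Product: 5 4-hydroxy-2,3-dimethoxycyclobut-2-en-1-one (racemic)
Conditions: LiAlH(O-t-Bu)3 (1.05 equiv), THF, –78 → –20 °C; then H2O
Reagents that add atoms: none
Why: Carbonyl 1,2-reduction by a hindered mono-hydride donor at low temperature, which should stop after one of the two equivalent vinylogous-ester carbonyls has reacted; the new carbinol center forms as a racemate and is destroyed in step 3.

Step 3
Reactants: 5 4-hydroxy-2,3-dimethoxycyclobut-2-en-1-one
Product: 6 3-methoxycyclobut-3-ene-1,2-dione
Conditions: conc. HCl (cat.), CH2Cl2, rt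
Reagents that add atoms: water, SMILES O (the oxygen of the new C2 carbonyl arrives from water)
Why: Acid-catalysed allylic transposition, in which ionisation of the C4 hydroxyl gives an allyl cation capped by the C2 methoxy group, water adds at C2 and the hemiketal loses methanol, leaving the dione with the C3=C4 double bond.

Step 4
Reactants: 3 2,2-dimethyl-3,4-dihydro-2H-pyran, 6 3-methoxycyclobut-3-ene-1,2-dione
Product: 8 4-hydroxy-3-methoxy-4-(6,6-dimethyl-5,6-dihydro-4H-pyran-2-yl)cyclobut-2-en-1-one (racemic), via lithiated dihydropyran 7 (not isolated)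
Conditions: 3, t-BuLi, THF/pentane, –78 → 0 °C; then 6, THF, –78 °C; aq. NH4Cl
Reagents that add atoms: none
Why: Vinylic α-lithiation of the cyclic enol ether followed by 1,2-addition of the alkenyllithium to a ketone, which should occur at C2 of 6 because this carbonyl, next to the methoxy-bearing carbon, is ketone-like whereas the C1 carbonyl is deactivated as the end of the vinylogous ester MeO–C3=C4–C1=O; the carbinol center is racemic and is lost on aromatisation.

Step 5
Reactants: 8 4-hydroxy-3-methoxy-4-(6,6-dimethyl-5,6-dihydro-4H-pyran-2-yl)cyclobut-2-en-1-one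
Product: 11 7-methoxy-2,2-dimethylchromane-5,8-diol, via dienylketene 9 (not isolated), via cyclohexadienone 10 (not isolated)
Conditions: degassed toluene, 110 °C, Ar; concentrated under Ar and used at once
Reagents that add atoms: none
Why: Heat should open the C1–C4 bond of 8 by conrotatory 4π electrocyclic ring opening, in which the hydroxyl turns outward, as oxygen donors on the sp3 carbon of a cyclobutene do, and the dihydropyranyl group turns inward, so that the (Z)-dienylketene 9 forms. The ketene carbon then bonds to the β-carbon of the enol ether by a thermal 6π electrocyclization, which closes the six-membered carbocycle and forms C5–C4a, and the cyclohexa-2,4-dienone 10 tautomerises to the aromatic diol. The closest known reaction type is the Moore rearrangement of 4-alkenyl- and 4-aryl-4-hydroxycyclobutenones to hydroquinones. The only new stereocenter, C4a of 10, is transient and is erased by aromatisation, so nothing has to be controlled there. The step needs outward rotation of the hydroxyl, which the donor character of this group secures and which reversible ring opening supports, since only the Z ketene can close. The placement of C7–OMe beside C8–OH with C6–H free is already fixed by the regiochemistry of step 4.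

Step 6
Reactants: 11 7-methoxy-2,2-dimethylchromane-5,8-diol, 12 3-phenylpropanoic acid
Product: 13 1-(5,8-dihydroxy-7-methoxy-2,2-dimethylchroman-6-yl)-3-phenylpropan-1-one
Conditions: BF3·OEt2 (solvent), 80 °C, Ar; then aq. NaOAc
Reagents that add atoms: none
Why: Friedel–Crafts acylation of a phenol with a carboxylic acid in BF3·OEt2 (direct, or by O-acylation and Fries rearrangement) at C6, the only unsubstituted ring position, which is activated by the ortho C5–OH, the ortho C7–OMe and the para ring oxygen on C8a, the product being held as a hydrogen-bonded ortho-hydroxy ketone.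

Step 7
Reactants: 13 1-(5,8-dihydroxy-7-methoxy-2,2-dimethylchroman-6-yl)-3-phenylpropan-1-one
Product: 14 7-methoxy-2,2-dimethyl-6-(3-phenylpropanoyl)chromane-5,8-diyl diacetate
Conditions: Ac2O, pyridine, DMAP (cat.), rt
Reagents that add atoms: acetic anhydride, SMILES CC(=O)OC(C)=O
Why: DMAP-catalysed O-acetylation (nucleophilic acyl substitution) of both phenols, which masks the hydroquinone so that DDQ in step 8 cannot oxidise it to the quinone.

Step 8
Reactants: 14 7-methoxy-2,2-dimethyl-6-(3-phenylpropanoyl)chromane-5,8-diyl diacetate
Product: 15 7-methoxy-2,2-dimethyl-6-(3-phenylpropanoyl)-2H-chromene-5,8-diyl diacetate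
Conditions: DDQ (1.5 equiv), 1,4-dioxane, 100 °C
Reagents that add atoms: none
Why: DDQ dehydrogenation of a 2,2-dimethylchroman, in which hydride abstraction from benzylic C4 gives a cation stabilised by the para C7–OMe and the ortho ring oxygen and loss of the C3 proton gives the C3=C4 double bond, no other alkene being possible because C2 is quaternary.

Step 9
Reactants: 15 7-methoxy-2,2-dimethyl-6-(3-phenylpropanoyl)-2H-chromene-5,8-diyl diacetate
Product: 16 Flemistrictin D, 1-(5,8-dihydroxy-7-methoxy-2,2-dimethyl-2H-chromen-6-yl)-3-phenylpropan-1-one
Conditions: K2CO3 (2.5 equiv), degassed MeOH, rt, Ar; then 1 M HCl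
Reagents that add atoms: none
Why: Base-mediated transesterification (methanolysis) of the two aryl acetates, which are far more labile than the aryl ketone, the methyl ether and the chromene, run with exclusion of air so that the freed hydroquinone is not oxidised.

## Compound list

1 | acrolein (prop-2-enal) | C=CC=O | starting material
2 | 2-methylpropene | CC(C)=C | starting material
3 | 2,2-dimethyl-3,4-dihydro-2H-pyran | CC1(C)CCC=CO1 | intermediate
4 | dimethyl squarate (3,4-dimethoxycyclobut-3-ene-1,2-dione) | COC1=C(OC)C(=O)C1=O | starting material
5 | 4-hydroxy-2,3-dimethoxycyclobut-2-en-1-one (racemic) | COC1=C(OC)C(O)C1=O | intermediate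
6 | 3-methoxycyclobut-3-ene-1,2-dione | COC1=CC(=O)C1=O | intermediate
7 | (6,6-dimethyl-5,6-dihydro-4H-pyran-2-yl)lithium | [Li]C1=CCCC(C)(C)O1 | intermediate
8 | 4-hydroxy-3-methoxy-4-(6,6-dimethyl-5,6-dihydro-4H-pyran-2-yl)cyclobut-2-en-1-one (racemic) | O=C1C=C(OC)C1(O)C1=CCCC(C)(C)O1 | intermediate
9 | (3Z)-4-(6,6-dimethyl-5,6-dihydro-4H-pyran-2-yl)-4-hydroxy-3-methoxybuta-1,3-dien-1-one | O=C=C/C(OC)=C(/O)C1=CCCC(C)(C)O1 | intermediate
10 | 8-hydroxy-7-methoxy-2,2-dimethyl-2,3,4,4a-tetrahydro-5H-chromen-5-one (racemic) | O=C1C=C(OC)C(O)=C2OC(C)(C)CCC12 | intermediate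
11 | 7-methoxy-2,2-dimethylchromane-5,8-diol | COc1cc(O)c2c(c1O)OC(C)(C)CC2 | intermediate
12 | 3-phenylpropanoic acid | OC(=O)CCc1ccccc1 | starting material
13 | 1-(5,8-dihydroxy-7-methoxy-2,2-dimethylchroman-6-yl)-3-phenylpropan-1-one | COc1c(O)c2OC(C)(C)CCc2c(O)c1C(=O)CCc1ccccc1 | intermediate
14 | 7-methoxy-2,2-dimethyl-6-(3-phenylpropanoyl)chromane-5,8-diyl diacetate | COc1c(OC(C)=O)c2OC(C)(C)CCc2c(OC(C)=O)c1C(=O)CCc1ccccc1 | intermediate
15 | 7-methoxy-2,2-dimethyl-6-(3-phenylpropanoyl)-2H-chromene-5,8-diyl diacetate | COc1c(OC(C)=O)c2OC(C)(C)C=Cc2c(OC(C)=O)c1C(=O)CCc1ccccc1 | intermediate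
16 | Flemistrictin D, 1-(5,8-dihydroxy-7-methoxy-2,2-dimethyl-2H-chromen-6-yl)-3-phenylpropan-1-one | COc1c(O)c2c(c(O)c1C(=O)CCc1ccccc1)C=CC(C)(C)O2 | target

## Step count and risks

Total step count: 9
Longest linear sequence: 8 steps (steps 2 to 9, from 4 to 16)

Steps most likely to fail:

Step 5 (key step). The electron-rich diol may be partly oxidised by traces of oxygen at 110 °C and on silica, so that the material is spread over two oxidation levels and is lost on purification. Fallback, setting out from 8 and returning at 11: after the thermolysis of 8 the crude mixture is not purified but stirred with Ag2O and MgSO4 in Et2O, which should convert all of it into 7-methoxy-2,2-dimethylchromane-5,8-dione F1, a quinone that can be chromatographed and stored. Shortly before step 6, F1 is reduced with aqueous Na2S2O4 in EtOAc under argon and the resulting 11 is used without chromatography.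

Step 6. The free hydroquinone may be oxidised, O-acylation may fail to go on to the ring, or the tertiary alkyl aryl ether may open in hot BF3·OEt2. Fallback, setting out from 11 and returning at 13: both phenols are protected with MOMCl and i-Pr2NEt in CH2Cl2 to give 7-methoxy-5,8-bis(methoxymethoxy)-2,2-dimethylchromane F2. Directed ortho-lithiation with n-BuLi and TMEDA in THF at 0 °C should take place at C6, the only aromatic C–H, which is flanked by a MOM ether and the methoxy group. The aryllithium is acylated with N-methoxy-N-methyl-3-phenylpropanamide F3 (from 12 with MeNHOMe·HCl, EDC·HCl and Et3N) to give 1-[7-methoxy-5,8-bis(methoxymethoxy)-2,2-dimethylchroman-6-yl]-3-phenylpropan-1-one F4. HCl in MeOH at 40 °C removes both MOM groups and gives 13.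

Step 8. Hydride abstraction may be slow from a ring that two acetoxy groups and the ketone have made less electron-rich, and dehydrogenation of the CH2–CH2 unit next to the ketone may compete. Fallback, setting out from 14 and returning at 15: radical benzylic bromination (Wohl–Ziegler; NBS, AIBN, PhCF3, 80 °C) should go to C4, since no aromatic C–H is left and the benzylic position on the oxygen-rich ring is expected to react faster than the side-chain benzylic CH2. It gives 4-bromo-7-methoxy-2,2-dimethyl-6-(3-phenylpropanoyl)chromane-5,8-diyl diacetate F5 (racemic). DBU in toluene at rt then eliminates HBr to give 15.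

Further compounds
F1 | step 5 | 7-methoxy-2,2-dimethylchromane-5,8-dione | COC1=CC(=O)C2=C(OC(C)(C)CC2)C1=O
F2 | step 6 | 7-methoxy-5,8-bis(methoxymethoxy)-2,2-dimethylchromane | COCOc1cc(OC)c(OCOC)c2OC(C)(C)CCc12
F3 | step 6 | N-methoxy-N-methyl-3-phenylpropanamide | CON(C)C(=O)CCc1ccccc1
F4 | step 6 | 1-[7-methoxy-5,8-bis(methoxymethoxy)-2,2-dimethylchroman-6-yl]-3-phenylpropan-1-one | COCOc1c(C(=O)CCc2ccccc2)c(OC)c(OCOC)c2OC(C)(C)CCc12
F5 | step 8 | 4-bromo-7-methoxy-2,2-dimethyl-6-(3-phenylpropanoyl)chromane-5,8-diyl diacetate (racemic) | COc1c(OC(C)=O)c2OC(C)(C)CC(Br)c2c(OC(C)=O)c1C(=O)CCc1ccccc1
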